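Readings and results stem from a simulated flask with made-up constants; the scatter is artificial.

Late times were what I had to reach in the maple flask, since the time asked about lies beyond its last reading at 2 h.

| flask | J | remark | time |
|---|---|---|---|
| maple | 0.072 M | the very flask that is asked about, followed so far |  |
| birch | 0.11 M | run made earlier |  |
| flask | 0.072 M |  | 5.0 h |

maple run (percent of the J charged)

| time / min | G / % | Z / % | J / % | D / % |
|---|---|---|---|---|
| 15.0 | 0.2 | 5.6 | 83.3 | 11.8 |
| 40.0 | 0.1 | 14.0 | 60.6 | 25.7 |
| 80.0 | 2.4 | 20.9 | 36.4 | 39.3 |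
| 120 | 3.6 | 25.5 | 22.0 | 50.4 |

birch run (percent of the J charged)

| time / h | G / % | Z / % | J / % | D / % |
|---|---|---|---|---|
| 0.833 | 0 | 15.5 | 53.3 | 29.8 |
| 2.00 | 2.9 | 24.7 | 22.3 | 49.1 |
| 2.50 | 4.3 | 27.3 | 14.4 | 54.7 |
| 4.00 | 6.7 | 28.7 | 4.6 | 60.7 |

(each reading ± 0.5 percentage points)



- where most of what was charged as J, at 5.0 h is found (Z / J / G / D)
- the largest share itself, whichever of these holds it, in percent of the J charged

So I counted turnovers. In the birch run c_J had fallen to 4.6% of the charge at 4.00 h, which gave the turnover rate, the number of factors of e by which c_J falls per hour, or first-order rate constant: 0.770 h⁻¹. The maple run, with its smaller charge, gave 0.757 h⁻¹, so I took the turnover rate as independent of the charge. At that birch reading D held 63.6% of the J spent, and I called this the D share, the selectivity.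

Two flasks could be solved in the head. If counting stopped at the birch reading, with 3.08 turnovers, D stood at 60.7%. Counted without end, my reckoning put D at the D share itself. The maple flask at 5.0 h had 3.85 turnovers, so I placed its D between the two, and I reckoned D at 62.3%. On that reading Z and G together took 36.4% of the J spent, so I expected D to hold the most.

The forecast said D at 62.5%, from 60.8% to 64.2%, on the ground that “D stays at a constant fraction of the J consumed”.

The maple flask gave D at 62.5%, under these equations.

    J → Z (k = 7.60 × 10⁻⁵ s⁻¹)
    J → D (k = 1.35 × 10⁻⁴ s⁻¹)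
    Z ⇌ G (K = 0.347, k = 3.29 × 10⁻⁵ s⁻¹)

With 0.18 M of J in place of 0.072 M, the neighbour flask held D at 62.5%. My 3.85 turnovers left 2.13% of J, and the maple flask held 2.24%. Read at 3.0 h instead, the count was 2.31 turnovers, which left 9.93%, and that neighbour flask held 10.2% of J.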